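**Retrosynthetic overview** (labdane numbering throughout)
- The target is (13R)-13-hydroxylabda-8(17),14-dien-19-yl tiglate. The C19 ester and the C13 carbinol are made last: the tertiary allylic alcohol comes from Sharpless epoxidation and iodide/Zn opening of a (13E)-allylic alcohol, whose C13–C16 unit comes from acetylide alkylation at C12 and Cp2ZrCl2-catalysed carboalumination.
- Key disconnection C8–C9: ring B with its C8(17) exocyclic methylene comes from a Ni(cod)2-mediated reductive coupling of a C5 but-3-ynyl arm (C6, C7, C8, C17) with a C10 (E)-enoyl arm (C9, C11, C12) on ring A.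
- Feature on which the strategy rests: ring A (C1–C5, C10) with quaternary C4 (axial oxygenated C19, equatorial C18), 5α-H and 10β-CH3 is ring A of (+)-podocarpic acid. Oxidative removal of C11–C14 of its phenol ring leaves the aromatic carbons C8 and C9 as the carboxyl ends of the two arms.
- Ring order: ring A is taken intact from the chiral pool; ring B is the only ring formed (step 10).

Key step: step 10

Remark on the chemistry (assumption): the acceptor arm is carried as the N-enoyl oxazolidin-2-one and not as a simple alkyl enoate, because plain enoates are assumed to be sluggish in nickel/organozinc alkyne cyclizations while enoyl imides are good partners; TBS = tert-butyldimethylsilyl.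

Step 1
Reactants: 1 (+)-podocarpic acid
Product: 2 podocarpa-8,11,13-triene-12,19-diol
Conditions: LiAlH4, THF, reflux; aq NaOH work-up
Reagents that add atoms: none
Why: Hydride reduction of the carboxylic acid: LiAlH4 in refluxing THF takes the hindered axial C19 acid (as its carboxylate) to the neopentyl primary alcohol without touching any stereocentre.

Step 2
Reactants: 2 podocarpa-8,11,13-triene-12,19-diol
Product: 3 12,19-bis(TBS-oxy)podocarpa-8,11,13-triene
Conditions: TBSCl (2.5 equiv), imidazole, DMF, rt → 40 °C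
Reagents that add atoms: tert-butyldimethylsilyl chloride, CC(C)(C)[Si](C)(C)Cl
Why: Imidazole-promoted silylation caps both hydroxyls; the aryl silyl ether is sacrificial (it keeps the ring electron-rich for step 3) and the C19 silyl ether is the protecting group carried to step 18.

Step 3
Reactants: 3 12,19-bis(TBS-oxy)podocarpa-8,11,13-triene
Product: 4 19-(TBS-oxy)-11,12,13,14-tetranor-8,9-secopodocarpane-8,9-dioic acid (ring A diacid: CO2H = C9 on C10, CH2CH2CO2H = C6–C8 on C5; 4β-CH2OTBS, 5α-H, 10β-CH3)
Conditions: RuCl3·xH2O (cat.), NaIO4 (excess), EtOAc/MeCN/H2O, rt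
Reagents that add atoms: sodium periodate, [Na+].[O-]I(=O)(=O)=O; water, O
Why: RuO4 arene degradation (RuCl3/NaIO4): the electron-rich silyloxy ring is oxidised away down to its two alkyl-bearing carbons, so C8 (on C7) and C9 (on C10) remain as carboxylic acids, C11–C14 leave as CO2, and ring A with its three stereocentres is untouched.

Step 4
Reactants: 4 ring A diacid
Product: 5 19-(TBS-oxy)-11,12,13,14-tetranor-8,9-secopodocarpane-8,9-diol
Conditions: BH3·SMe2, THF, 0 °C → reflux; MeOH quench
Reagents that add atoms: none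
Why: Borane reduction of carboxylic acids converts both acids into primary alcohols (the hindered C9 acid on quaternary C10 needs the heating) and is inert towards the silyl ether.

Step 5
Reactants: 5 ring A 8,9-diol
Product: 6 9-hydroxy-19-(TBS-oxy)-11,12,13,14-tetranor-8,9-secopodocarpan-8-al
Conditions: TEMPO (cat.), PhI(OAc)2 (1.1 equiv), CH2Cl2, rt
Reagents that add atoms: none
Why: TEMPO/PhI(OAc)2 oxidation is strongly sensitive to steric hindrance, so the unhindered C8 primary alcohol should be oxidised to the aldehyde while the neopentyl C9 alcohol (on quaternary C10) is left, and without water the aldehyde is not oxidised further.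

Step 6
Reactants: 6 C8 aldehyde with free C9 alcohol; 7 dimethyl (1-diazo-2-oxopropyl)phosphonate
Product: 8 19-(TBS-oxy)-11,12,13,14,15,16-hexanor-8,9-secolabd-8(17)-yn-9-ol (C5 arm CH2CH2C≡CH, C10 arm CH2OH)
Conditions: K2CO3, MeOH, 0 °C → rt
Reagents that add atoms: none
Why: Ohira–Bestmann (Seyferth–Gilbert) homologation: methanolysis of 7 gives the diazomethylphosphonate anion, which adds to the C8 aldehyde and, after loss of phosphate and N2 and 1,2-hydride shift of the alkylidene carbene, gives the terminal alkyne C8≡C17 under conditions mild enough for the free C9 alcohol and the silyl ether.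

Step 7
Reactants: 8 alkynol
Product: 9 19-(TBS-oxy)-11,12,13,14,15,16-hexanor-8,9-secolabd-8(17)-yn-9-al
Conditions: Dess–Martin periodinane, CH2Cl2, rt
Reagents that add atoms: none
Why: Dess–Martin oxidation takes the hindered neopentyl C9 alcohol to the aldehyde, which has no α-hydrogen and cannot epimerise or enolise, and leaves the terminal alkyne alone.

Step 8
Reactants: 10 2-(diethoxyphosphoryl)acetic acid; 11 1,3-oxazolidin-2-one
Product: 12 diethyl [2-oxo-2-(2-oxo-1,3-oxazolidin-3-yl)ethyl]phosphonate
Conditions: DCC, DMAP (cat.), CH2Cl2, 0 °C → rt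
Reagents that add atoms: none
Why: DCC/DMAP N-acylation of oxazolidin-2-one by the carboxylic acid (Steglich-type coupling) gives the imide-stabilised Horner–Wadsworth–Emmons reagent in one step.

Step 9
Reactants: 9 alkynyl aldehyde; 12 phosphonate imide
Product: 13 3-[(9E)-19-(TBS-oxy)-13,14,15,16-tetranor-8,9-secolabd-9(11)-en-8(17)-yn-12-oyl]-1,3-oxazolidin-2-one (C5 but-3-ynyl arm, C10 (E)-CH=CH–C(=O)N arm)
Conditions: NaH, THF, 0 °C; then 9, rt → 45 °C
Reagents that add atoms: none
Why: Horner–Wadsworth–Emmons olefination of the non-enolisable C9 aldehyde with the sodium salt of 12 gives the (E)-enoyl imide under thermodynamic control of the oxaphosphetane, installing C11 and C12 together with the activating oxazolidinone.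

Step 10
Reactants: 13 alkynyl (E)-enoyl imide
Product: 14 3-[19-(TBS-oxy)-13,14,15,16-tetranorlabd-8(17)-en-12-oyl]-1,3-oxazolidin-2-one (trans-decalin; 5α-H, 9α-H, 10β-CH3)
Conditions: Ni(cod)2 (10 mol%), PPh3 (50 mol%), Et2Zn (3 equiv), THF, 0 °C → rt; aq NH4Cl
Reagents that add atoms: none
Why: Zerovalent nickel binds the alkyne and the s-cis enoyl imide and undergoes oxidative cyclization to a seven-membered oxa-nickelacycle (a divalent nickel O-enolate) that already contains the C8–C9 bond; ethyl transfer from Et2Zn gives a zinc enolate and an ethyl(alkenyl)nickel species, which under PPh3 undergoes β-hydride elimination (ethene) and C–H reductive elimination to put hydrogen on C17, and the zinc enolate is protonated at C11 on work-up. The closest known reaction type is the Ni(cod)2/PPh3/Et2Zn reductive cyclization of alkynyl enones, together with nickel/organozinc cyclizations of alkynyl N-enoyl oxazolidinones. Ring B closes in the 6-exo mode at both partners (exo-dig at the alkyne, exo-trig at the enoyl alkene), C8 and C9 becoming ring atoms while C17 and C11 stay outside. The new stereocentre C9 is set by the chair of ring A, which holds the C5 and C10 arms trans-diequatorial so that ring B can only form as the trans-fused chair, and by the enoyl rotamer in which C9–H eclipses C10–C5, which places C11 equatorial (β) and H-9 axial (α). The step needs cyclization to outrun conjugate ethylation, and hydrogen rather than ethyl transfer to C17: the first is secured by the neopentylic, tether-preorganised β-carbon C9, the second by the excess of PPh3 over nickel.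

Step 11
Reactants: 14 decalin imide
Product: 15 19-(TBS-oxy)-13,14,15,16-tetranorlabd-8(17)-en-12-ol
Conditions: LiBH4, H2O (1 equiv), Et2O, 0 °C → rt
Reagents that add atoms: none
Why: LiBH4 reductive cleavage of the N-acyl oxazolidinone at the exocyclic carbonyl gives the C12 primary alcohol and releases the oxazolidinone; the 8(17)-alkene and the silyl ether are inert.

Step 12
Reactants: 15 C12 alcohol
Product: 16 12-iodo-19-(TBS-oxy)-13,14,15,16-tetranorlabd-8(17)-ene
Conditions: I2, PPh3, imidazole, CH2Cl2, 0 °C → rt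
Reagents that add atoms: iodine, II
Why: Appel-type iodination (PPh3/I2/imidazole) converts the unhindered primary alcohol into the iodide by SN2 displacement of the oxyphosphonium ion.

Step 13
Reactants: 16 C12 iodide
Product: 17 19-(TBS-oxy)-15,16-dinorlabd-8(17)-en-13-yne
Conditions: LiC≡CH·H2NCH2CH2NH2, DMSO, rt
Reagents that add atoms: lithium acetylide–ethylenediamine complex, [Li+].[C-]#C.NCCN
Why: SN2 alkylation of lithium acetylide in DMSO by the unbranched primary iodide adds C13 and C14 as a terminal alkyne.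

Step 14
Reactants: 17 terminal alkyne
Product: 20 (13E)-19-(TBS-oxy)labda-8(17),13-dien-15-ol, via alkenyldimethylalane 18 (not isolated), via lithium alkenylbutyldimethylaluminate 19 (not isolated)
Conditions: Me3Al, Cp2ZrCl2, CH2Cl2, rt; evaporate; n-BuLi, hexane/THF, −30 °C; (CH2O)n, rt
Reagents that add atoms: trimethylaluminium, C[Al](C)C; formaldehyde (as paraformaldehyde), C=O
Why: Cp2ZrCl2-catalysed methylalumination of the terminal alkyne (Negishi carboalumination) adds CH3 to C13 and aluminium to C14 in a syn fashion, and the derived alkenyl aluminate attacks formaldehyde with retention, which fixes the (13E) geometry; the 1,1-disubstituted 8(17)-alkene does not carbometalate.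

Step 15
Reactants: 20 (13E)-allylic alcohol
Product: 21 (13R,14R)-13,14-epoxy-19-(TBS-oxy)labd-8(17)-en-15-ol
Conditions: Ti(OiPr)4 (cat.), D-(−)-diethyl tartrate (cat.), t-BuOOH, 4 Å MS, CH2Cl2, −20 °C
Reagents that add atoms: tert-butyl hydroperoxide, CC(C)(C)OO
Why: Katsuki–Sharpless asymmetric epoxidation: with D-(−)-diethyl tartrate the Ti(OiPr)4/t-BuOOH complex delivers oxygen to the face of the (E)-trisubstituted allylic alcohol that gives the (13R,14R)-epoxide (reagent control, the mirror image of the (2S,3S) outcome of the L-(+)-ester), and the isolated 8(17)-alkene is not epoxidised.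

Step 16
Reactants: 21 epoxy alcohol
Product: 22 (13R,14S)-13,14-epoxy-15-iodo-19-(TBS-oxy)labd-8(17)-ene
Conditions: I2, PPh3, imidazole, Et2O/MeCN, 0 °C
Reagents that add atoms: iodine, II
Why: Appel-type iodination of the primary epoxy alcohol under imidazole buffering replaces OH by I without opening the epoxide (the C14 descriptor changes only through the priority change).

Step 17
Reactants: 22 epoxy iodide
Product: 23 (13R)-19-(TBS-oxy)labda-8(17),14-dien-13-ol
Conditions: Zn dust, EtOH, reflux
Reagents that add atoms: none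
Why: Zn inserts into the C15–I bond and the organozinc undergoes β-elimination with opening of the epoxide at C14–O (reductive epoxide opening), giving the 14-ene and the tertiary C13 alcohol whose C13–O bond, and thus the (13R) configuration set in step 15, is never broken.

Step 18
Reactants: 23 silyl-protected tertiary allylic alcohol
Product: 24 (13R)-labda-8(17),14-diene-13,19-diol
Conditions: Bu4NF, THF, rt → 50 °C
Reagents that add atoms: none
Why: Fluoride-induced desilylation frees the C19 primary alcohol; the tertiary allylic alcohol and both alkenes are stable to Bu4NF.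

Step 19
Reactants: 24 13,19-diol; 25 tiglic acid
Product: 26 (13R)-13-hydroxylabda-8(17),14-dien-19-yl (2E)-2-methylbut-2-enoate (target)
Conditions: DCC, DMAP, CH2Cl2, rt
Reagents that add atoms: none
Why: Steglich esterification: the DMAP-activated acyl group is taken up by the primary C19 alcohol while the tertiary allylic C13 alcohol is too hindered to acylate, and the thermodynamically stable (E)-geometry of the tiglate is retained.

**Compound list**
1 | (+)-podocarpic acid (12-hydroxypodocarpa-8,11,13-trien-19-oic acid) | Oc1ccc2CC[C@H]3[C@@](C)(C(=O)O)CCC[C@]3(C)c2c1 | starting material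
2 | podocarpa-8,11,13-triene-12,19-diol | Oc1ccc2CC[C@H]3[C@@](C)(CO)CCC[C@]3(C)c2c1 | intermediate
3 | 12,19-bis(TBS-oxy)podocarpa-8,11,13-triene | CC(C)(C)[Si](C)(C)Oc1ccc2CC[C@H]3[C@@](C)(CO[Si](C)(C)C(C)(C)C)CCC[C@]3(C)c2c1 | intermediate
4 | 19-(TBS-oxy)-11,12,13,14-tetranor-8,9-secopodocarpane-8,9-dioic acid | OC(=O)CC[C@H]1[C@@](C)(CO[Si](C)(C)C(C)(C)C)CCC[C@]1(C)C(=O)O | intermediate
5 | 19-(TBS-oxy)-11,12,13,14-tetranor-8,9-secopodocarpane-8,9-diol | OCCC[C@H]1[C@@](C)(CO[Si](C)(C)C(C)(C)C)CCC[C@]1(C)CO | intermediate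
6 | 9-hydroxy-19-(TBS-oxy)-11,12,13,14-tetranor-8,9-secopodocarpan-8-al | O=CCC[C@H]1[C@@](C)(CO[Si](C)(C)C(C)(C)C)CCC[C@]1(C)CO | intermediate
7 | dimethyl (1-diazo-2-oxopropyl)phosphonate | CC(=O)C(=[N+]=[N-])P(=O)(OC)OC | starting material
8 | 19-(TBS-oxy)-11,12,13,14,15,16-hexanor-8,9-secolabd-8(17)-yn-9-ol | C#CCC[C@H]1[C@@](C)(CO[Si](C)(C)C(C)(C)C)CCC[C@]1(C)CO | intermediate
9 | 19-(TBS-oxy)-11,12,13,14,15,16-hexanor-8,9-secolabd-8(17)-yn-9-al | C#CCC[C@H]1[C@@](C)(CO[Si](C)(C)C(C)(C)C)CCC[C@]1(C)C=O | intermediate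
10 | 2-(diethoxyphosphoryl)acetic acid | CCOP(=O)(OCC)CC(=O)O | starting material
11 | 1,3-oxazolidin-2-one | O=C1NCCO1 | starting material
12 | diethyl [2-oxo-2-(2-oxo-1,3-oxazolidin-3-yl)ethyl]phosphonate | CCOP(=O)(OCC)CC(=O)N1CCOC1=O | intermediate
13 | 3-[(9E)-19-(TBS-oxy)-13,14,15,16-tetranor-8,9-secolabd-9(11)-en-8(17)-yn-12-oyl]-1,3-oxazolidin-2-one | C#CCC[C@H]1[C@@](C)(CO[Si](C)(C)C(C)(C)C)CCC[C@]1(C)/C=C/C(=O)N2CCOC2=O | intermediate
14 | 3-[19-(TBS-oxy)-13,14,15,16-tetranorlabd-8(17)-en-12-oyl]-1,3-oxazolidin-2-one | O=C(C[C@H]1C(=C)CC[C@H]2[C@@](C)(CO[Si](C)(C)C(C)(C)C)CCC[C@]12C)N3CCOC3=O | intermediate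
15 | 19-(TBS-oxy)-13,14,15,16-tetranorlabd-8(17)-en-12-ol | OCC[C@H]1C(=C)CC[C@H]2[C@@](C)(CO[Si](C)(C)C(C)(C)C)CCC[C@]12C | intermediate
16 | 12-iodo-19-(TBS-oxy)-13,14,15,16-tetranorlabd-8(17)-ene | ICC[C@H]1C(=C)CC[C@H]2[C@@](C)(CO[Si](C)(C)C(C)(C)C)CCC[C@]12C | intermediate
17 | 19-(TBS-oxy)-15,16-dinorlabd-8(17)-en-13-yne | C#CCC[C@H]1C(=C)CC[C@H]2[C@@](C)(CO[Si](C)(C)C(C)(C)C)CCC[C@]12C | intermediate
18 | (13E)-14-(dimethylalumanyl)-19-(TBS-oxy)-15-norlabda-8(17),13-diene | C[Al](C)/C=C(C)/CC[C@H]1C(=C)CC[C@H]2[C@@](C)(CO[Si](C)(C)C(C)(C)C)CCC[C@]12C | intermediate (not isolated)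
19 | lithium butyl(dimethyl)[(13E)-19-(TBS-oxy)-15-norlabda-8(17),13-dien-14-yl]aluminate | [Li+].CCCC[Al-](C)(C)/C=C(C)/CC[C@H]1C(=C)CC[C@H]2[C@@](C)(CO[Si](C)(C)C(C)(C)C)CCC[C@]12C | intermediate (not isolated)
20 | (13E)-19-(TBS-oxy)labda-8(17),13-dien-15-ol | OC/C=C(C)/CC[C@H]1C(=C)CC[C@H]2[C@@](C)(CO[Si](C)(C)C(C)(C)C)CCC[C@]12C | intermediate
21 | (13R,14R)-13,14-epoxy-19-(TBS-oxy)labd-8(17)-en-15-ol | OC[C@H]1O[C@]1(C)CC[C@H]2C(=C)CC[C@H]3[C@@](C)(CO[Si](C)(C)C(C)(C)C)CCC[C@]23C | intermediate
22 | (13R,14S)-13,14-epoxy-15-iodo-19-(TBS-oxy)labd-8(17)-ene | IC[C@H]1O[C@]1(C)CC[C@H]2C(=C)CC[C@H]3[C@@](C)(CO[Si](C)(C)C(C)(C)C)CCC[C@]23C | intermediate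
23 | (13R)-19-(TBS-oxy)labda-8(17),14-dien-13-ol | C=C[C@](C)(O)CC[C@H]1C(=C)CC[C@H]2[C@@](C)(CO[Si](C)(C)C(C)(C)C)CCC[C@]12C | intermediate
24 | (13R)-labda-8(17),14-diene-13,19-diol | C=C[C@](C)(O)CC[C@H]1C(=C)CC[C@H]2[C@@](C)(CO)CCC[C@]12C | intermediate
25 | tiglic acid ((2E)-2-methylbut-2-enoic acid) | C/C=C(\C)C(=O)O | starting material
26 | (13R)-13-hydroxylabda-8(17),14-dien-19-yl (2E)-2-methylbut-2-enoate | C=C[C@](C)(O)CC[C@H]1C(=C)CC[C@H]2[C@@](C)(COC(=O)/C(C)=C/C)CCC[C@]12C | target

**Step count and risks**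
Total step count: 19. Longest linear sequence: 18 steps (1 to 26 through steps 1–7 and 9–19); step 8 is a one-step side branch to reagent 12.

Steps most likely to fail:

1. Step 10 (key step). Closure of a six-membered ring by oxidative cyclization at nickel is slower than the five-membered cases, so conjugate ethylation of the enoyl imide, ethyl instead of hydrogen transfer to C17, or oligomerisation of the terminal alkyne may outrun it. The fallback sets out from 13 and replaces the organometallic coupling by a radical chain. Bu3SnH and AIBN in refluxing benzene (slow addition) add a stannyl radical to C17; the C8 vinyl radical closes 6-exo onto C9 of the enoyl imide through the same ring A-controlled chair, and the α-acyl radical is reduced. This should give 3-[17-(tributylstannyl)-19-(TBS-oxy)-13,14,15,16-tetranorlabd-8(17)-en-12-oyl]-1,3-oxazolidin-2-one F1. Stirring with silica gel in CH2Cl2 protodestannylates the vinylstannane, and the route is rejoined at 14.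

2. Step 3. Degradation of the silyl-capped arene may stall at partly oxidised stages, and the acidic periodate medium may cause loss of the C19 silyl ether. The fallback sets out from 3 and changes both the substrate and the cleavage chemistry. K2CO3 in MeOH removes only the aryl silyl ether to give 19-(TBS-oxy)podocarpa-8,11,13-trien-12-ol F2. The free phenol ring is then cleaved by exhaustive ozonolysis (O3, CH2Cl2/MeOH, −78 °C) and the ozonolysis products, including any C8,C9-diketone, are taken to the diacid with alkaline H2O2 (aq NaOH, 0 °C → rt, then acidification to pH 4). The route is rejoined at 4.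

3. Step 5. Site selectivity between the two primary alcohols may be incomplete, or the hydroxy aldehyde may close to the lactol and be oxidised on to the seven-membered lactone. The fallback sets out from 4 and moves the differentiation to the ester stage.
   - Both acids are methylated (TMSCHN2, MeOH/toluene) to dimethyl 19-(TBS-oxy)-11,12,13,14-tetranor-8,9-secopodocarpane-8,9-dioate F3.
   - LiBH4 (THF, rt) reduces only the unhindered C8 ester, the C9 ester on quaternary C10 being inert, to methyl 8-hydroxy-19-(TBS-oxy)-11,12,13,14-tetranor-8,9-secopodocarpan-9-oate F4.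
   - Dess–Martin oxidation gives methyl 8-oxo-19-(TBS-oxy)-11,12,13,14-tetranor-8,9-secopodocarpan-9-oate F5.
   - Ohira–Bestmann alkynylation with 7 (K2CO3, MeOH) gives methyl 19-(TBS-oxy)-11,12,13,14,15,16-hexanor-8,9-secolabd-8(17)-yn-9-oate F6.
   - LiAlH4 (Et2O, 0 °C → rt) reduces the hindered ester, and the route is rejoined at 8.

**Further compounds**
F1 | step 10 | 3-[17-(tributylstannyl)-19-(TBS-oxy)-13,14,15,16-tetranorlabd-8(17)-en-12-oyl]-1,3-oxazolidin-2-one | CCCC[Sn](CCCC)(CCCC)C=C1CC[C@H]2[C@@](C)(CO[Si](C)(C)C(C)(C)C)CCC[C@]2(C)[C@H]1CC(=O)N3CCOC3=O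
F2 | step 3 | 19-(TBS-oxy)podocarpa-8,11,13-trien-12-ol | Oc1ccc2CC[C@H]3[C@@](C)(CO[Si](C)(C)C(C)(C)C)CCC[C@]3(C)c2c1
F3 | step 5 | dimethyl 19-(TBS-oxy)-11,12,13,14-tetranor-8,9-secopodocarpane-8,9-dioate | COC(=O)CC[C@H]1[C@@](C)(CO[Si](C)(C)C(C)(C)C)CCC[C@]1(C)C(=O)OC
F4 | step 5 | methyl 8-hydroxy-19-(TBS-oxy)-11,12,13,14-tetranor-8,9-secopodocarpan-9-oate | OCCC[C@H]1[C@@](C)(CO[Si](C)(C)C(C)(C)C)CCC[C@]1(C)C(=O)OC
F5 | step 5 | methyl 8-oxo-19-(TBS-oxy)-11,12,13,14-tetranor-8,9-secopodocarpan-9-oate | O=CCC[C@H]1[C@@](C)(CO[Si](C)(C)C(C)(C)C)CCC[C@]1(C)C(=O)OC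
F6 | step 5 | methyl 19-(TBS-oxy)-11,12,13,14,15,16-hexanor-8,9-secolabd-8(17)-yn-9-oate | C#CCC[C@H]1[C@@](C)(CO[Si](C)(C)C(C)(C)C)CCC[C@]1(C)C(=O)OC
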